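**Plan**

- Ring A is a 6-aryloxysalicylate. Its C1(CO2Me)–C2(O)–C3(H)–C4(CH3) segment corresponds to C3–C6 of a 3-carbomethoxy-4-acetoxy-6-methyl-2-pyrone, and C5–C6 with the ether oxygen corresponds to an ethynyl ether of ring B.
- Retrosynthesis: the benzylic acetate and the two phenols go back to a MOM/acetyl-protected diaryl ether. Ring A is then cut at C4–C5 and C1–C6 (CO2 restored) into the pyrone and the aryl ethynyl ether. The O–C(sp) bond is cut to the ring B phenol and trichloroethylene.
- Forward: the pyrone ring is made first (steps 1–2) and ring B is elaborated from 2-hydroxy-5-methoxybenzaldehyde (steps 3–10). Ring A is closed last, on the ring B oxygen (step 11), and three steps adjust the protecting groups.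
- Stereochemistry: the target has no stereocentre. The E geometry of the dichlorovinyl ether and the bridgeheads of the lactone adduct are transient.

Key step: step 11

Assumption: the terminal ynol ether 19 is taken to survive as a cold, base-washed solution for immediate use and is never stored neat. Ring A is numbered C1 (ester), C2 (hydroxyl), C4 (methyl), C6 (ether oxygen); ring B is numbered C1 (ether oxygen), C2 (hydroxyl), C4 (methoxy), C6 (acetoxymethyl).

**Route**

Step 1
Reactants: 1 2,2,6-trimethyl-4H-1,3-dioxin-4-one; 2 dimethyl malonate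
Product: 5 methyl 4-hydroxy-6-methyl-2-oxo-2H-pyran-3-carboxylate, via acetylketene 3 (not isolated), via dimethyl 2-(3-oxobutanoyl)propanedioate 4 (not isolated)
Conditions: 2, NaH (1.05 equiv), toluene with a little THF, 0 °C; add 1, 110 °C; 1 M HCl work-up
Reagents that add atoms: none
Why: Thermal retro-[4+2] fragmentation of the dioxinone releases acetylketene, the sodium malonate is C-acylated by it, and the ketone enolate oxygen of the resulting tricarbonyl closes onto a malonate ester with loss of methoxide (acylketene trapping followed by lactonisation).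

Step 2
Reactants: 5 methyl 4-hydroxy-6-methyl-2-oxo-2H-pyran-3-carboxylate
Product: 6 methyl 4-acetoxy-6-methyl-2-oxo-2H-pyran-3-carboxylate
Conditions: AcCl, Et3N, THF, 0 °C; filtration of the ammonium salt, no aqueous work-up
Reagents that add atoms: acetyl chloride, CC(Cl)=O
Why: O-acylation of the acidic 4-hydroxyl (a vinylogous carboxylic acid); C3 is blocked by the ester, so no C-acylation or O-to-C acyl shift can follow, and the anhydrous work-up spares the reactive enol acetate.

Step 3
Reactants: 7 2-hydroxy-5-methoxybenzaldehyde
Product: 8 3-bromo-2-hydroxy-5-methoxybenzaldehyde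
Conditions: Br2, NaOAc, AcOH, rt
Reagents that add atoms: bromine, BrBr
Why: Electrophilic aromatic bromination directed ortho by the hydroxyl group, whose para position is blocked by the methoxy group and whose other ortho position carries the aldehyde.

Step 4
Reactants: 8 3-bromo-2-hydroxy-5-methoxybenzaldehyde
Product: 9 2-(benzyloxy)-3-bromo-5-methoxybenzaldehyde
Conditions: BnBr, K2CO3, DMF, 50 °C
Reagents that add atoms: benzyl bromide, BrCc1ccccc1
Why: Williamson ether synthesis on the acidic salicylaldehyde phenol; the benzyl group marks the oxygen that later becomes the diaryl ether oxygen.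

Step 5
Reactants: 9 2-(benzyloxy)-3-bromo-5-methoxybenzaldehyde
Product: 10 [2-(benzyloxy)-3-bromo-5-methoxyphenyl]methanol
Conditions: NaBH4, MeOH/THF, 0 °C
Reagents that add atoms: none
Why: Hydride reduction of the aldehyde; the aryl bromide and the benzyl ether are inert to NaBH4.

Step 6
Reactants: 10 [2-(benzyloxy)-3-bromo-5-methoxyphenyl]methanol
Product: 11 2-(benzyloxy)-3-(hydroxymethyl)-5-methoxyphenol
Conditions: Pd2(dba)3 (2 mol%, zerovalent palladium source), tBuXPhos (8 mol%), KOH (4 equiv), 1,4-dioxane/H2O, 100 °C; then dilute HCl to pH 5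
Reagents that add atoms: potassium hydroxide, [K+].[OH-]
Why: Palladium-catalysed hydroxylation of an aryl bromide (Buchwald-type C–O coupling with hydroxide): oxidative addition, bromide/hydroxide exchange and C–O reductive elimination driven by the bulky biaryl phosphine, with the primary alcohol a spectator in the water-rich medium.

Step 7
Reactants: 11 2-(benzyloxy)-3-(hydroxymethyl)-5-methoxyphenol
Product: 12 2-(benzyloxy)-5-methoxy-1-(methoxymethoxy)-3-[(methoxymethoxy)methyl]benzene
Conditions: MOMCl (3 equiv), iPr2NEt (4 equiv), CH2Cl2, 0 to 40 °C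
Reagents that add atoms: chloromethyl methyl ether, COCCl
Why: O-alkylation of both the phenol and the primary alcohol with the reactive α-chloro ether (MOM protection), giving two base- and organolithium-stable acetals in one operation.

Step 8
Reactants: 12 2-(benzyloxy)-5-methoxy-1-(methoxymethoxy)-3-[(methoxymethoxy)methyl]benzene
Product: 13 4-methoxy-2-(methoxymethoxy)-6-[(methoxymethoxy)methyl]phenol
Conditions: H2 (1 atm), Pd/C (10% palladium on carbon), EtOAc, rt, stopped at full conversion
Reagents that add atoms: none
Why: Catalytic hydrogenolysis of the aryl benzyl ether, which cleaves much faster than the benzylic C–O bond of the ring B MOM acetal, frees only the central phenol.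

Step 9
Reactants: 13 4-methoxy-2-(methoxymethoxy)-6-[(methoxymethoxy)methyl]phenol; 14 trichloroethylene
Product: 16 2-{[(E)-1,2-dichloroethenyl]oxy}-5-methoxy-1-(methoxymethoxy)-3-[(methoxymethoxy)methyl]benzene, via dichloroacetylene 15 (not isolated)
Conditions: KH, THF, 0 °C; 14, −40 °C to rt
Reagents that add atoms: none
Why: First stage of the Greene ynol ether synthesis: base-induced loss of HCl from trichloroethylene gives dichloroacetylene, to which the hindered phenoxide adds in anti fashion, so the E-dichlorovinyl ether results and the crowded oxygen is bonded to a small sp2 carbon.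

Step 10
Reactants: 16 2-{[(E)-1,2-dichloroethenyl]oxy}-5-methoxy-1-(methoxymethoxy)-3-[(methoxymethoxy)methyl]benzene
Product: 19 2-(ethynyloxy)-5-methoxy-1-(methoxymethoxy)-3-[(methoxymethoxy)methyl]benzene, via chloroethynyl ether 17 (not isolated), via lithium acetylide 18 (not isolated)
Conditions: n-BuLi (2.2 equiv), THF, −78 to −40 °C; MeOH, −78 °C; cold extraction, short basic Al2O3 plug, kept as a toluene solution at −20 °C
Reagents that add atoms: none
Why: Second stage of the Greene sequence: vinylic deprotonation and loss of LiCl give the chloroalkyne, chlorine–lithium exchange gives the lithium acetylide, and protonation at low temperature delivers the terminal ynol ether, while the MOM acetals are not lithiated at −78 °C.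

Step 11
Reactants: 6 methyl 4-acetoxy-6-methyl-2-oxo-2H-pyran-3-carboxylate; 19 2-(ethynyloxy)-5-methoxy-1-(methoxymethoxy)-3-[(methoxymethoxy)methyl]benzene
Product: 21 methyl 2-acetoxy-6-{4-methoxy-2-(methoxymethoxy)-6-[(methoxymethoxy)methyl]phenoxy}-4-methylbenzoate, via bridged lactone 20 (not isolated)
Conditions: 6 (2 equiv), 2,6-di-tert-butyl-4-methylpyridine (0.2 equiv), degassed toluene, 80 °C, 19 added slowly by syringe pump; then 100 °C until CO2 evolution ends
Reagents that add atoms: none
Why: The pyrone, made electron-poor by the C3 ester and the lactone carbonyl, serves as the diene across C3 and C6 in an inverse-electron-demand [4+2] cycloaddition with the electron-rich ynol ether, and the bridged lactone 20 then loses CO2 by retro-[4+2] cycloreversion to give the benzene ring directly because the two-carbon partner is an alkyne. The closest known reaction type is the salicylate synthesis from 3-carbomethoxy-2-pyrones and ketene acetals or ynamines, of which an aryl ethynyl ether is a less nucleophilic member of the same heteroatom-substituted class. Ring A closes by an intermolecular [4+2] annulation that forms C4–C5 and C1–C6 in one operation (no chain cyclisation is involved), and aromatisation is the cycloreversion, not an elimination. No stereocentre survives: the two bridgeheads of 20 are tied by the bicycle, form as a racemate and become sp2 carbons on CO2 loss. The selectivity needed is regiochemical and is secured by matched polarisation: the terminal alkyne carbon, the nucleophilic β-position of the ynol ether, bonds first to pyrone C6, the electrophilic δ-terminus, while the oxygen-bearing carbon with its developing positive charge closes onto C3, where ester and lactone carbonyl hold the developing negative charge, so the ether oxygen ends ortho to the ester. Slow addition of 19 into excess 6 with a hindered pyridine keeps the alkyne concentration and any acid low, so that polymerisation and hydration of the ynol ether should not compete.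

Step 12
Reactants: 21 methyl 2-acetoxy-6-{4-methoxy-2-(methoxymethoxy)-6-[(methoxymethoxy)methyl]phenoxy}-4-methylbenzoate
Product: 22 methyl 2-hydroxy-6-[2-hydroxy-6-(hydroxymethyl)-4-methoxyphenoxy]-4-methylbenzoate
Conditions: HCl (2 M in MeOH), 40 °C
Reagents that add atoms: none
Why: Acid-catalysed acetal exchange removes both MOM groups as dimethoxymethane and transesterification removes the aryl acetate; the methyl ester is degenerate in methanol, and the benzylic alcohol should not ionise because its carbon is meta to both strong donors of ring B.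

Step 13
Reactants: 22 methyl 2-hydroxy-6-[2-hydroxy-6-(hydroxymethyl)-4-methoxyphenoxy]-4-methylbenzoate
Product: 23 methyl 2-acetoxy-6-[2-acetoxy-6-(acetoxymethyl)-4-methoxyphenoxy]-4-methylbenzoate
Conditions: Ac2O (5 equiv), pyridine, DMAP (cat.), CH2Cl2, rt
Reagents that add atoms: acetic anhydride, CC(=O)OC(C)=O
Why: Exhaustive DMAP-catalysed acetylation esterifies the primary alcohol and both phenols, including the hydrogen-bonded salicylate hydroxyl, so no selectivity is asked of this step.

Step 14
Reactants: 23 methyl 2-acetoxy-6-[2-acetoxy-6-(acetoxymethyl)-4-methoxyphenoxy]-4-methylbenzoate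
Product: 24 methyl 2-{2-[(acetyloxy)methyl]-6-hydroxy-4-methoxyphenoxy}-6-hydroxy-4-methylbenzoate (betaethrin A)
Conditions: pyrrolidine (2.2 equiv), CH2Cl2, 0 °C
Reagents that add atoms: none
Why: Chemoselective aminolysis of the two aryl acetates, which are active esters with phenoxide leaving groups, should be far faster than that of the primary benzylic acetate, and the 2,6-disubstituted methyl benzoate is too hindered to react.

**Compound list**

1 | 2,2,6-trimethyl-4H-1,3-dioxin-4-one | CC1=CC(=O)OC(C)(C)O1 | starting material
2 | dimethyl malonate | COC(=O)CC(=O)OC | starting material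
3 | acetylketene (not isolated) | CC(=O)C=C=O | intermediate
4 | dimethyl 2-(3-oxobutanoyl)propanedioate (not isolated) | COC(=O)C(C(=O)CC(C)=O)C(=O)OC | intermediate
5 | methyl 4-hydroxy-6-methyl-2-oxo-2H-pyran-3-carboxylate | COC(=O)C1=C(O)C=C(C)OC1=O | intermediate
6 | methyl 4-acetoxy-6-methyl-2-oxo-2H-pyran-3-carboxylate | COC(=O)C1=C(OC(C)=O)C=C(C)OC1=O | intermediate
7 | 2-hydroxy-5-methoxybenzaldehyde | COc1ccc(O)c(C=O)c1 | starting material
8 | 3-bromo-2-hydroxy-5-methoxybenzaldehyde | COc1cc(Br)c(O)c(C=O)c1 | intermediate
9 | 2-(benzyloxy)-3-bromo-5-methoxybenzaldehyde | COc1cc(Br)c(OCc2ccccc2)c(C=O)c1 | intermediate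
10 | [2-(benzyloxy)-3-bromo-5-methoxyphenyl]methanol | COc1cc(Br)c(OCc2ccccc2)c(CO)c1 | intermediate
11 | 2-(benzyloxy)-3-(hydroxymethyl)-5-methoxyphenol | COc1cc(O)c(OCc2ccccc2)c(CO)c1 | intermediate
12 | 2-(benzyloxy)-5-methoxy-1-(methoxymethoxy)-3-[(methoxymethoxy)methyl]benzene | COCOCc1cc(OC)cc(OCOC)c1OCc1ccccc1 | intermediate
13 | 4-methoxy-2-(methoxymethoxy)-6-[(methoxymethoxy)methyl]phenol | COCOCc1cc(OC)cc(OCOC)c1O | intermediate
14 | trichloroethylene | ClC=C(Cl)Cl | starting material
15 | dichloroacetylene (not isolated) | ClC#CCl | intermediate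
16 | 2-{[(E)-1,2-dichloroethenyl]oxy}-5-methoxy-1-(methoxymethoxy)-3-[(methoxymethoxy)methyl]benzene | COCOCc1cc(OC)cc(OCOC)c1O/C(Cl)=C\Cl | intermediate
17 | 2-[(chloroethynyl)oxy]-5-methoxy-1-(methoxymethoxy)-3-[(methoxymethoxy)methyl]benzene (not isolated) | COCOCc1cc(OC)cc(OCOC)c1OC#CCl | intermediate
18 | lithium 2-{4-methoxy-2-(methoxymethoxy)-6-[(methoxymethoxy)methyl]phenoxy}ethynide (not isolated) | COCOCc1cc(OC)cc(OCOC)c1OC#C[Li] | intermediate
19 | 2-(ethynyloxy)-5-methoxy-1-(methoxymethoxy)-3-[(methoxymethoxy)methyl]benzene | COCOCc1cc(OC)cc(OCOC)c1OC#C | intermediate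
20 | methyl 5-acetoxy-8-{4-methoxy-2-(methoxymethoxy)-6-[(methoxymethoxy)methyl]phenoxy}-1-methyl-3-oxo-2-oxabicyclo[2.2.2]octa-5,7-diene-4-carboxylate (racemic, one enantiomer drawn, not isolated) | C[C@]12OC(=O)[C@](C(=O)OC)(C(OC(C)=O)=C1)C(Oc3c(OCOC)cc(OC)cc3COCOC)=C2 | intermediate
21 | methyl 2-acetoxy-6-{4-methoxy-2-(methoxymethoxy)-6-[(methoxymethoxy)methyl]phenoxy}-4-methylbenzoate | COC(=O)c1c(OC(C)=O)cc(C)cc1Oc1c(OCOC)cc(OC)cc1COCOC | intermediate
22 | methyl 2-hydroxy-6-[2-hydroxy-6-(hydroxymethyl)-4-methoxyphenoxy]-4-methylbenzoate | COC(=O)c1c(O)cc(C)cc1Oc1c(O)cc(OC)cc1CO | intermediate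
23 | methyl 2-acetoxy-6-[2-acetoxy-6-(acetoxymethyl)-4-methoxyphenoxy]-4-methylbenzoate | COC(=O)c1c(OC(C)=O)cc(C)cc1Oc1c(OC(C)=O)cc(OC)cc1COC(C)=O | intermediate
24 | methyl 2-{2-[(acetyloxy)methyl]-6-hydroxy-4-methoxyphenoxy}-6-hydroxy-4-methylbenzoate (betaethrin A) | COC(=O)c1c(O)cc(C)cc1Oc1c(O)cc(OC)cc1COC(C)=O | target

**Step count**

Total: 14 steps. Longest linear sequence: 12 steps (steps 3–14, from 2-hydroxy-5-methoxybenzaldehyde); the pyrone branch (steps 1–2) joins at step 11.

**Steps most likely to fail**

Step 11 (ring A cycloaddition). The ynol ether may polymerise faster than it adds, or it may attack C4 of the pyrone and displace acetate in place of cycloaddition. The fallback reverses the polarity of the annulation. From dichlorovinyl ether 16 the acetylide 18 is generated as in step 10 and trapped with methyl chloroformate to give methyl 3-{4-methoxy-2-(methoxymethoxy)-6-[(methoxymethoxy)methyl]phenoxy}prop-2-ynoate F1, a stable push–pull alkyne. A normal-demand Diels–Alder reaction of F1 with 3-methyl-1,1-bis(trimethylsilyloxy)buta-1,3-diene F2 (one pot from 3-methylbut-2-enoic acid, LiN(iPr)2 (2 equiv), TMSCl) in toluene at 110 °C should join the diene CH2 terminus to the aryloxy-bearing β-carbon. Loss of trimethylsilanol and desilylation on mild acidic work-up should then give methyl 2-hydroxy-6-{4-methoxy-2-(methoxymethoxy)-6-[(methoxymethoxy)methyl]phenoxy}-4-methylbenzoate F3. The acid methanolysis of step 12, applied to F3, brings the route back at triol 22.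

Step 10 (terminal ynol ether). Hydration to the aryl acetate or polymerisation may consume the terminal ynol ether during quench and isolation. The fallback sets out from 16: the acetylide 18 is silylated with TMSCl to give ({4-methoxy-2-(methoxymethoxy)-6-[(methoxymethoxy)methyl]phenoxy}ethynyl)trimethylsilane F4, a capped ynol ether that can be chromatographed and stored. F4 replaces 19 in the cycloaddition with 6 (toluene, 110 °C); the β-silyl group supports the same polarisation, and loss of CO2 should give methyl 2-acetoxy-6-{4-methoxy-2-(methoxymethoxy)-6-[(methoxymethoxy)methyl]phenoxy}-4-methyl-5-(trimethylsilyl)benzoate F5. The silyl group sits ortho to the ether oxygen and para to the C2 oxygen of ring A, so the acid methanolysis of step 12 should remove it by ipso-protonation together with the MOM and acetyl groups, and the route is rejoined at triol 22.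

Step 6 (hydroxylation). The arylpalladium intermediate may be diverted by the free benzylic alcohol (palladium alkoxide formation and β-hydride elimination), leading to hydrodebromination and alcohol oxidation. The fallback sets out from 10: the alcohol is first protected (MOMCl, iPr2NEt) as 2-(benzyloxy)-1-bromo-5-methoxy-3-[(methoxymethoxy)methyl]benzene F6. Bromine–lithium exchange (n-BuLi, THF, −78 °C), borylation with B(OMe)3 and oxidation with H2O2/NaOH should give 2-(benzyloxy)-5-methoxy-3-[(methoxymethoxy)methyl]phenol F7. A second MOM protection of F7 returns to the route at 12.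

**Further compounds**

F1 | step 11 | methyl 3-{4-methoxy-2-(methoxymethoxy)-6-[(methoxymethoxy)methyl]phenoxy}prop-2-ynoate | COC(=O)C#COc1c(OCOC)cc(OC)cc1COCOC
F2 | step 11 | 3-methyl-1,1-bis(trimethylsilyloxy)buta-1,3-diene | CC(=C)C=C(O[Si](C)(C)C)O[Si](C)(C)C
F3 | step 11 | methyl 2-hydroxy-6-{4-methoxy-2-(methoxymethoxy)-6-[(methoxymethoxy)methyl]phenoxy}-4-methylbenzoate | COC(=O)c1c(O)cc(C)cc1Oc1c(OCOC)cc(OC)cc1COCOC
F4 | step 10 | ({4-methoxy-2-(methoxymethoxy)-6-[(methoxymethoxy)methyl]phenoxy}ethynyl)trimethylsilane | COCOCc1cc(OC)cc(OCOC)c1OC#C[Si](C)(C)C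
F5 | step 10 | methyl 2-acetoxy-6-{4-methoxy-2-(methoxymethoxy)-6-[(methoxymethoxy)methyl]phenoxy}-4-methyl-5-(trimethylsilyl)benzoate | COC(=O)c1c(OC(C)=O)cc(C)c([Si](C)(C)C)c1Oc1c(OCOC)cc(OC)cc1COCOC
F6 | step 6 | 2-(benzyloxy)-1-bromo-5-methoxy-3-[(methoxymethoxy)methyl]benzene | COCOCc1cc(OC)cc(Br)c1OCc1ccccc1
F7 | step 6 | 2-(benzyloxy)-5-methoxy-3-[(methoxymethoxy)methyl]phenol | COCOCc1cc(OC)cc(O)c1OCc1ccccc1
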